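## Retrosynthetic overview

- The target comes from O‑methylation of a diosphenolate made by an anionic oxy‑Cope shift of allyl from C5 to C3a of a 5‑allyl‑5‑hydroxy dienone, itself from allyl addition to the dihydrobenzofuran‑5,6‑dione.
- That ortho‑quinone comes from periodate oxidation of the cis‑2‑aryl‑3‑methyl‑dihydrobenzofuran guaiacol, whose furan ring is closed by a Mitsunobu reaction (inversion at C2) on an anti 1‑aryl‑2‑(2‑hydroxyaryl)propan‑1‑ol.
- The diol comes from the aryl Grignard reagent and the lactol obtained by ozonolysis of an ortho‑(pent‑3‑en‑2‑yl)phenol.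
- The C3–C3a bond and the C3 centre come from an aromatic Claisen rearrangement with 1,3‑chirality transfer of an aryl (R,Z)‑pent‑3‑en‑2‑yl ether, built from the phenol and ethyl (S)‑lactate.
- Ring order: the benzene ring is bought, the dihydrofuran ring is closed in step 6, and the carbocycle is dearomatised to the cyclohexadienone last (steps 8–10).

Assumption: 3‑(benzyloxy)‑4‑methoxyphenol (1) and (3,4,5‑trimethoxyphenyl)magnesium bromide (8, 0.5 M in THF) are bought as catalogue items.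

## Route

Step 1
Reactants: 1 3‑(benzyloxy)‑4‑methoxyphenol; 2 ethyl (S)‑lactate
Product: 3 ethyl (2R)‑2‑[3‑(benzyloxy)‑4‑methoxyphenoxy]propanoate
Conditions: PPh3, DIAD, THF, 0 °C → rt
Reagents that add atoms: none
Why: Mitsunobu etherification, in which the phenol displaces the activated lactate hydroxyl by SN2 with clean inversion, so the bought (S) centre becomes the (R) aryloxy centre.

Step 2
Reactants: 3 ethyl (2R)‑2‑[3‑(benzyloxy)‑4‑methoxyphenoxy]propanoate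
Product: 5 2‑(benzyloxy)‑1‑methoxy‑4‑{[(2R,3Z)‑pent‑3‑en‑2‑yl]oxy}benzene, via aryloxypropanal 4 (not isolated)
Conditions: DIBAL‑H, CH2Cl2, −78 °C; then EtPPh3Br/KHMDS (THF), −78 °C → rt
Reagents that add atoms: ethyltriphenylphosphonium bromide CC[P+](c1ccccc1)(c1ccccc1)c1ccccc1.[Br-]
Why: DIBAL‑H stops at the aluminium hemiacetal and the salt‑free non‑stabilised Wittig ylide gives the (Z)‑alkene without touching the α‑aryloxy centre; the few percent of (E)‑isomer are removed on AgNO3–silica because they would transfer chirality in the opposite sense.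

Step 3
Reactants: 5 2‑(benzyloxy)‑1‑methoxy‑4‑{[(2R,3Z)‑pent‑3‑en‑2‑yl]oxy}benzene
Product: 6 5‑(benzyloxy)‑4‑methoxy‑2‑[(2R,3E)‑pent‑3‑en‑2‑yl]phenol
Conditions: PhNEt2, 185 °C, sealed tube
Reagents that add atoms: none
Why: Aromatic Claisen ([3,3]‑sigmatropic) rearrangement to the unhindered ortho position para to OBn; A1,3 strain with the (Z)‑γ‑methyl forces the α‑methyl outward, so the C–O centre is transferred suprafacially to the new benzylic centre (R) with an (E)‑alkene.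

Step 4
Reactants: 6 5‑(benzyloxy)‑4‑methoxy‑2‑[(2R,3E)‑pent‑3‑en‑2‑yl]phenol
Product: 7 (3S)‑6‑(benzyloxy)‑5‑methoxy‑3‑methyl‑2,3‑dihydro‑1‑benzofuran‑2‑ol (both anomers)
Conditions: O3, CH2Cl2–MeOH, −78 °C (Sudan III end‑point); then Me2S, −78 °C → rt
Reagents that add atoms: ozone [O-][O+]=O
Why: Ozonolysis with reductive work‑up cleaves the alkene faster than the arene, and the α‑aryl aldehyde is trapped at once by the ortho‑phenol as the lactol, which shields the C3 centre from enolisation.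

Step 5
Reactants: 7 (3S)‑6‑(benzyloxy)‑5‑methoxy‑3‑methyl‑2,3‑dihydro‑1‑benzofuran‑2‑ol; 8 (3,4,5‑trimethoxyphenyl)magnesium bromide
Product: 9 5‑(benzyloxy)‑2‑[(1S,2S)‑1‑hydroxy‑1‑(3,4,5‑trimethoxyphenyl)propan‑2‑yl]‑4‑methoxyphenol
Conditions: 8 (3.2 equiv), THF, −78 → 0 °C; aq. NH4Cl
Reagents that add atoms: none
Why: Grignard addition to the ring‑opened lactolate, where the aldehyde is formed already chelated to the phenoxide‑bound magnesium (Cram‑chelate model) and the aryl group adds anti to the C3 methyl, giving the anti (1S) carbinol.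

Step 6
Reactants: 9 5‑(benzyloxy)‑2‑[(1S,2S)‑1‑hydroxy‑1‑(3,4,5‑trimethoxyphenyl)propan‑2‑yl]‑4‑methoxyphenol
Product: 10 (2R,3S)‑6‑(benzyloxy)‑5‑methoxy‑3‑methyl‑2‑(3,4,5‑trimethoxyphenyl)‑2,3‑dihydro‑1‑benzofuran
Conditions: PPh3, DIAD, THF, 0 °C → rt
Reagents that add atoms: none
Why: Intramolecular Mitsunobu etherification (5‑exo‑tet SN2), in which the phenol attacks the activated benzylic carbinol with inversion, turning (1S) into (2R) and placing aryl and methyl cis.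

Step 7
Reactants: 10 (2R,3S)‑6‑(benzyloxy)‑5‑methoxy‑3‑methyl‑2‑(3,4,5‑trimethoxyphenyl)‑2,3‑dihydro‑1‑benzofuran
Product: 11 (2R,3S)‑5‑methoxy‑3‑methyl‑2‑(3,4,5‑trimethoxyphenyl)‑2,3‑dihydro‑1‑benzofuran‑6‑ol
Conditions: H2 (1 atm), 10% Pd/C, EtOAc, rt
Reagents that add atoms: none
Why: Hydrogenolysis of the primary benzyl aryl ether is much faster than cleavage of the hindered secondary benzylic C2–O bond of the ring.

Step 8
Reactants: 11 (2R,3S)‑5‑methoxy‑3‑methyl‑2‑(3,4,5‑trimethoxyphenyl)‑2,3‑dihydro‑1‑benzofuran‑6‑ol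
Product: 12 (2R,3S)‑3‑methyl‑2‑(3,4,5‑trimethoxyphenyl)‑2,3‑dihydro‑1‑benzofuran‑5,6‑dione
Conditions: NaIO4, MeCN–H2O, 0 °C; used at once
Reagents that add atoms: water O
Why: Adler periodate oxidation of a guaiacol, in which water attacks the methoxy‑bearing ortho carbon and methanol is lost, giving a 4‑alkoxy‑5‑alkyl ortho‑quinone (stabilised as a vinylogous ester) without touching C2 or C3.

Step 9
Reactants: 12 (2R,3S)‑3‑methyl‑2‑(3,4,5‑trimethoxyphenyl)‑2,3‑dihydro‑1‑benzofuran‑5,6‑dione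
Product: 13 (2R,3S,5RS)‑5‑allyl‑5‑hydroxy‑3‑methyl‑2‑(3,4,5‑trimethoxyphenyl)‑2,3‑dihydro‑1‑benzofuran‑6(5H)‑one
Conditions: In, allyl bromide, DMF, rt (reagent pre‑formed); then 12, −40 → 0 °C; used at once
Reagents that add atoms: allyl bromide C=CCBr
Why: Barbier‑type allylindium 1,2‑addition goes to the C5 carbonyl, the only one not deactivated as a vinylogous ester, giving the ortho‑quinol as C5 epimers with allyl preferentially on the face away from the pseudo‑axial C3 methyl (5R).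

Step 10
Reactants: 13 (2R,3S,5RS)‑5‑allyl‑5‑hydroxy‑3‑methyl‑2‑(3,4,5‑trimethoxyphenyl)‑2,3‑dihydro‑1‑benzofuran‑6(5H)‑one
Product: 15 (2R,3S,3aS)‑3a‑allyl‑5‑methoxy‑3‑methyl‑2‑(3,4,5‑trimethoxyphenyl)‑3,3a‑dihydro‑1‑benzofuran‑6(2H)‑one (target), via potassium diosphenolate 14 (not isolated)
Conditions: KHMDS, 18‑crown‑6, THF, −78 → 0 °C; then Me2SO4, 0 °C
Reagents that add atoms: dimethyl sulfate COS(=O)(=O)OC
Why: Anionic oxy‑Cope ([3,3]‑sigmatropic) rearrangement moves allyl suprafacially from C5 to C3a, the (5R) epimer (allyl anti to methyl and aryl) rearranging fastest to set 3aS, and the naked diosphenolate is O‑methylated; any 3a‑epimer is removed by chromatography.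

## Compound list

1 | 3‑(benzyloxy)‑4‑methoxyphenol | Oc1ccc(OC)c(OCc2ccccc2)c1 | starting material
2 | ethyl (S)‑lactate | C[C@H](O)C(=O)OCC | starting material
3 | ethyl (2R)‑2‑[3‑(benzyloxy)‑4‑methoxyphenoxy]propanoate | C[C@@H](Oc1ccc(OC)c(OCc2ccccc2)c1)C(=O)OCC | intermediate
4 | (2R)‑2‑[3‑(benzyloxy)‑4‑methoxyphenoxy]propanal | C[C@@H](Oc1ccc(OC)c(OCc2ccccc2)c1)C=O | intermediate (not isolated)
5 | 2‑(benzyloxy)‑1‑methoxy‑4‑{[(2R,3Z)‑pent‑3‑en‑2‑yl]oxy}benzene | C[C@@H](Oc1ccc(OC)c(OCc2ccccc2)c1)/C=C\C | intermediate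
6 | 5‑(benzyloxy)‑4‑methoxy‑2‑[(2R,3E)‑pent‑3‑en‑2‑yl]phenol | C/C=C/[C@@H](C)c1cc(OC)c(OCc2ccccc2)cc1O | intermediate
7 | (3S)‑6‑(benzyloxy)‑5‑methoxy‑3‑methyl‑2,3‑dihydro‑1‑benzofuran‑2‑ol (anomer mixture) | C[C@H]1c2cc(OC)c(OCc3ccccc3)cc2OC1O | intermediate
8 | (3,4,5‑trimethoxyphenyl)magnesium bromide | COc1cc([Mg]Br)cc(OC)c1OC | starting material
9 | 5‑(benzyloxy)‑2‑[(1S,2S)‑1‑hydroxy‑1‑(3,4,5‑trimethoxyphenyl)propan‑2‑yl]‑4‑methoxyphenol | C[C@H]([C@H](O)c1cc(OC)c(OC)c(OC)c1)c1cc(OC)c(OCc2ccccc2)cc1O | intermediate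
10 | (2R,3S)‑6‑(benzyloxy)‑5‑methoxy‑3‑methyl‑2‑(3,4,5‑trimethoxyphenyl)‑2,3‑dihydro‑1‑benzofuran | C[C@H]1c2cc(OC)c(OCc3ccccc3)cc2O[C@H]1c1cc(OC)c(OC)c(OC)c1 | intermediate
11 | (2R,3S)‑5‑methoxy‑3‑methyl‑2‑(3,4,5‑trimethoxyphenyl)‑2,3‑dihydro‑1‑benzofuran‑6‑ol | C[C@H]1c2cc(OC)c(O)cc2O[C@H]1c1cc(OC)c(OC)c(OC)c1 | intermediate
12 | (2R,3S)‑3‑methyl‑2‑(3,4,5‑trimethoxyphenyl)‑2,3‑dihydro‑1‑benzofuran‑5,6‑dione | C[C@H]1C2=CC(=O)C(=O)C=C2O[C@H]1c1cc(OC)c(OC)c(OC)c1 | intermediate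
13 | (2R,3S,5RS)‑5‑allyl‑5‑hydroxy‑3‑methyl‑2‑(3,4,5‑trimethoxyphenyl)‑2,3‑dihydro‑1‑benzofuran‑6(5H)‑one (C5 epimers, 5R productive) | C[C@H]1C2=CC(O)(CC=C)C(=O)C=C2O[C@H]1c1cc(OC)c(OC)c(OC)c1 | intermediate
14 | potassium (2R,3S,3aS)‑3a‑allyl‑3‑methyl‑6‑oxo‑2‑(3,4,5‑trimethoxyphenyl)‑2,3,3a,6‑tetrahydro‑1‑benzofuran‑5‑olate | C=CC[C@]12C=C([O-])C(=O)C=C1O[C@@H](c1cc(OC)c(OC)c(OC)c1)[C@H]2C.[K+] | intermediate (not isolated)
15 | (2R,3S,3aS)‑3a‑allyl‑5‑methoxy‑3‑methyl‑2‑(3,4,5‑trimethoxyphenyl)‑3,3a‑dihydro‑1‑benzofuran‑6(2H)‑one | C=CC[C@]12C=C(OC)C(=O)C=C1O[C@@H](c1cc(OC)c(OC)c(OC)c1)[C@H]2C | target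

## Step count and risks

Total steps: 10. Longest linear sequence: 10 (1/2 → 15; 8 is bought).

**Step 3** (Claisen of the Z‑configured secondary ether). Risks are retro‑ene loss of pentadiene, abnormal‑Claisen scrambling at 185 °C, and loss of ee from residual E‑ether. The fallback sets out from 1, which is coupled under Mitsunobu conditions with lipase‑resolved (R,E)‑pent‑3‑en‑2‑ol to give 2‑(benzyloxy)‑1‑methoxy‑4‑{[(2S,3E)‑pent‑3‑en‑2‑yl]oxy}benzene F1. This geometrically pure E‑ether rearranges under Eu(fod)3 catalysis (CHCl3, 50 °C), well below the temperature of the side reactions, through a chair with both methyl groups equatorial. It comes back to the route at 6.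

**Step 5** (sense of addition to the lactol). The chelate argument is the least secure stereochemical call in the route. Felkin–Anh addition could prevail and give the syn (1R,2S) carbinol, which the Mitsunobu closure would turn into the trans ring. The fallback sets out from 6:
- the phenol is converted (Tf2O, pyridine) into 5‑(benzyloxy)‑4‑methoxy‑2‑[(2R,3E)‑pent‑3‑en‑2‑yl]phenyl trifluoromethanesulfonate F2;
- ozonolysis gives the free aldehyde (2S)‑2‑[4‑(benzyloxy)‑5‑methoxy‑2‑(trifluoromethanesulfonyloxy)phenyl]propanal F3, which has no phenoxide and so cannot chelate;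
- addition of 8 at −78 °C under Felkin–Anh control gives the syn carbinol 5‑(benzyloxy)‑2‑[(1R,2S)‑1‑hydroxy‑1‑(3,4,5‑trimethoxyphenyl)propan‑2‑yl]‑4‑methoxyphenyl trifluoromethanesulfonate F4;
- Pd‑catalysed intramolecular C–O coupling (Pd(OAc)2, t‑BuXPhos, Cs2CO3, PhMe, 80 °C) closes the ring with retention at the carbinol carbon, so the cis compound results again.

It comes back to the route at 10.

**Step 10** (oxy‑Cope on the epimeric ortho‑quinol). Only the 5R epimer leads to the target, so the yield is capped by the C5 ratio from step 9. The ortho‑quinol 13 may also dimerise, and the alkoxide can shift allyl to O6 with aromatisation. The fallback sets out from 12, which is treated with allyltrimethylsilane and TiCl4 (CH2Cl2, −78 °C). Hosomi–Sakurai conjugate attack on the titanium‑chelated quinone at C3a, from the face anti to methyl and aryl, gives the diosphenol (2R,3S,3aS)‑3a‑allyl‑5‑hydroxy‑3‑methyl‑2‑(3,4,5‑trimethoxyphenyl)‑3,3a‑dihydro‑1‑benzofuran‑6(2H)‑one F5. O‑Methylation with TMSCHN2 (MeOH–PhMe) brings it back to the route at 15.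

## Further compounds

F1 | step 3 | 2‑(benzyloxy)‑1‑methoxy‑4‑{[(2S,3E)‑pent‑3‑en‑2‑yl]oxy}benzene | C[C@H](Oc1ccc(OC)c(OCc2ccccc2)c1)/C=C/C
F2 | step 5 | 5‑(benzyloxy)‑4‑methoxy‑2‑[(2R,3E)‑pent‑3‑en‑2‑yl]phenyl trifluoromethanesulfonate | C/C=C/[C@@H](C)c1cc(OC)c(OCc2ccccc2)cc1OS(=O)(=O)C(F)(F)F
F3 | step 5 | (2S)‑2‑[4‑(benzyloxy)‑5‑methoxy‑2‑(trifluoromethanesulfonyloxy)phenyl]propanal | C[C@H](C=O)c1cc(OC)c(OCc2ccccc2)cc1OS(=O)(=O)C(F)(F)F
F4 | step 5 | 5‑(benzyloxy)‑2‑[(1R,2S)‑1‑hydroxy‑1‑(3,4,5‑trimethoxyphenyl)propan‑2‑yl]‑4‑methoxyphenyl trifluoromethanesulfonate | C[C@H]([C@@H](O)c1cc(OC)c(OC)c(OC)c1)c1cc(OC)c(OCc2ccccc2)cc1OS(=O)(=O)C(F)(F)F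
F5 | step 10 | (2R,3S,3aS)‑3a‑allyl‑5‑hydroxy‑3‑methyl‑2‑(3,4,5‑trimethoxyphenyl)‑3,3a‑dihydro‑1‑benzofuran‑6(2H)‑one | C=CC[C@]12C=C(O)C(=O)C=C1O[C@@H](c1cc(OC)c(OC)c(OC)c1)[C@H]2C
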